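C1 is the ring CH carrying the side chain, C2 the CMe2 carbon, C3 the carbinol, C4 and C5 the ring methylenes, C6 the carbon bearing the exocyclic methylene; the side chain runs C1′ to C16′.
Retrosynthesis cuts the sp3–sp2 bond C2′–C3′ (ring fragment as a C2′ alkylzinc, side chain as a C19 (E)-2-iodoalkene from farnesol and propyne), then the ring bond C6–C1, then C1=C1′ (olefination) and C4–C5 (propargylation of a C4 triflate).
Enabling feature: C6 carries the methylene and lies six atoms from C1, so a 2-bromoalkene at C6 gives a vinyl radical that closes the only ring 6-exo onto C1, the β-carbon of a C1=C1′ enoate; C4–C3(O)–C2(Me2)–C1 is the intact carbon chain of (R)-pantolactone.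
Forward order: pantolactone, C4–C5 alkylation, C1 enoate, bromoalkene, ring closure (the single ring), C1′ ester to C2′ iodide, Negishi union with the farnesol-derived iodoalkene, desilylation.
Stereochemistry: C3 (S) is the untouched carbinol of (R)-pantolactone; C1 (R) is set in the ring closure, cis to the C3 oxygen, by a chair transition state with both groups equatorial; the C3′ alkene (E) comes from syn hydrozirconation–iodination and a stereoretentive coupling, and the C7′ and C11′ alkenes from (2E,6E)-farnesol.

Key step: step 11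

Assumption: under equilibrating acetalisation triol 2 is taken to give the six-membered 1,3-dioxane 3 with the aryl group equatorial; the lithio derivative of 5 is drawn in its propargyl form 6 and 1,3-dilithiopropyne 24 with covalent C–Li bonds.

Step 1
Reactants: 1 (R)-pantolactone
Product: 2 (2R)-3,3-dimethylbutane-1,2,4-triol
Conditions: LiAlH4, THF, 0 °C → reflux; aq NaOH work-up
Reagents that add atoms: none
Why: LiAlH4 reduces the lactone to the diol (ester-to-alcohol hydride reduction), and the carbinol centre has no epimerisation pathway once the carbonyl is gone.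

Step 2
Reactants: 2 (2R)-3,3-dimethylbutane-1,2,4-triol
Product: 3 [(2R,4R)-2-(4-methoxyphenyl)-5,5-dimethyl-1,3-dioxan-4-yl]methanol
Conditions: 4-MeOC6H4CH(OMe)2, PPTS (cat.), CH2Cl2, rt
Reagents that add atoms: 4-methoxybenzaldehyde dimethyl acetal, COc1ccc(C(OC)OC)cc1
Why: Acid-catalysed transacetalisation under thermodynamic control should favour the 5,5-dimethyl-1,3-dioxane spanning the secondary and neopentyl hydroxyls, with the aryl group equatorial and cis to the C4 substituent (new acetal centre 2R), leaving free only the primary hydroxyl that becomes ring C4.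

Step 3
Reactants: 3 [(2R,4R)-2-(4-methoxyphenyl)-5,5-dimethyl-1,3-dioxan-4-yl]methanol
Product: 4 [(2R,4R)-2-(4-methoxyphenyl)-5,5-dimethyl-1,3-dioxan-4-yl]methyl trifluoromethanesulfonate
Conditions: Tf2O, 2,6-lutidine, CH2Cl2, −78 °C; used crude at once
Reagents that add atoms: trifluoromethanesulfonic anhydride, O=S(=O)(OS(=O)(=O)C(F)(F)F)C(F)(F)F
Why: Triflation of the unhindered primary alcohol under hindered-base buffering (O-sulfonylation) gives a leaving group reactive enough for a β-alkoxy carbon, and the acetal is stable to the basic, cold medium.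

Step 4
Reactants: 4 [(2R,4R)-2-(4-methoxyphenyl)-5,5-dimethyl-1,3-dioxan-4-yl]methyl trifluoromethanesulfonate; 5 1-(trimethylsilyl)propyne
Product: 8 (2R,4S)-4-(but-3-yn-1-yl)-2-(4-methoxyphenyl)-5,5-dimethyl-1,3-dioxane, via [3-(trimethylsilyl)prop-2-yn-1-yl]lithium 6 (not isolated), via trimethyl{4-[(2R,4S)-2-(4-methoxyphenyl)-5,5-dimethyl-1,3-dioxan-4-yl]but-1-yn-1-yl}silane 7 (not isolated)
Conditions: 5, n-BuLi, THF, −78 → −20 °C; then 4, −78 → −20 °C; then MeOH, K2CO3, rt
Reagents that add atoms: none
Why: The silyl-capped propargyllithium alkylates the primary triflate at its propargylic carbon (SN2 alkylation, forming C4–C5), and methanolysis of the alkynyl C–Si bond in the same flask frees the terminal alkyne; the stereocentre is not involved and its descriptor changes only through the priority switch.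

Step 5
Reactants: 8 (2R,4S)-4-(but-3-yn-1-yl)-2-(4-methoxyphenyl)-5,5-dimethyl-1,3-dioxane
Product: 9 (3S)-3-[(4-methoxybenzyl)oxy]-2,2-dimethylhept-6-yn-1-ol
Conditions: i-Bu2AlH (3 equiv), CH2Cl2, −78 → 0 °C; aq potassium sodium tartrate work-up
Reagents that add atoms: none
Why: In this regioselective reductive opening of a p-methoxybenzylidene acetal, the aluminium hydride coordinates the less hindered primary-side oxygen and reduces the oxocarbenium ion, so the PMB ether stays on the secondary oxygen and the neopentyl alcohol is released.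

Step 6
Reactants: 9 (3S)-3-[(4-methoxybenzyl)oxy]-2,2-dimethylhept-6-yn-1-ol
Product: 10 (3S)-3-[(4-methoxybenzyl)oxy]-2,2-dimethylhept-6-ynal
Conditions: Dess–Martin periodinane, NaHCO3, CH2Cl2, rt
Reagents that add atoms: none
Why: Dess–Martin oxidation takes the primary alcohol to the aldehyde under buffered conditions, and the product has no α-hydrogen, so it can neither enolise nor eliminate the β-alkoxy group.

Step 7
Reactants: 10 (3S)-3-[(4-methoxybenzyl)oxy]-2,2-dimethylhept-6-ynal; 11 trimethyl phosphonoacetate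
Product: 13 methyl (2E,5S)-5-[(4-methoxybenzyl)oxy]-4,4-dimethylnon-2-en-8-ynoate, via sodium (dimethoxyphosphoryl)(methoxycarbonyl)methanide 12 (not isolated)
Conditions: 11 (slight excess over NaH), NaH, THF, 0 °C; then 10, 0 °C → rt
Reagents that add atoms: none
Why: Horner–Wadsworth–Emmons olefination of a non-enolisable aldehyde with a stabilised phosphonate anion should give the (E)-enoate through the reversible, thermodynamically governed addition–elimination pathway, and the anion is too weak a base to deprotonate the terminal alkyne.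

Step 8
Reactants: 13 methyl (2E,5S)-5-[(4-methoxybenzyl)oxy]-4,4-dimethylnon-2-en-8-ynoate
Product: 14 methyl (2E,5S)-5-hydroxy-4,4-dimethylnon-2-en-8-ynoate
Conditions: DDQ, CH2Cl2/pH 7 buffer, 0 °C → rt
Reagents that add atoms: none
Why: Oxidative PMB cleavage by DDQ (benzylic hydride abstraction, then hydrolysis of the hemiacetal) spares the enoate, the alkyne and the stereocentre, and the (E)-hydroxy enoate cannot lactonise.

Step 9
Reactants: 14 methyl (2E,5S)-5-hydroxy-4,4-dimethylnon-2-en-8-ynoate
Product: 15 methyl (2E,5S)-5-[(tert-butyldimethylsilyl)oxy]-4,4-dimethylnon-2-en-8-ynoate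
Conditions: TBSOTf, 2,6-lutidine, CH2Cl2, 0 °C → rt
Reagents that add atoms: tert-butyldimethylsilyl trifluoromethanesulfonate, CC(C)(C)[Si](C)(C)OS(=O)(=O)C(F)(F)F
Why: Silyl ether formation with the reactive silyl triflate overcomes the hindrance of the neopentyl-type secondary alcohol and replaces the benzylic ether, which could lose a hydrogen to the later vinyl radical or be cleaved by the bromoborane.

Step 10
Reactants: 15 methyl (2E,5S)-5-[(tert-butyldimethylsilyl)oxy]-4,4-dimethylnon-2-en-8-ynoate
Product: 17 methyl (2E,5S)-8-bromo-5-[(tert-butyldimethylsilyl)oxy]-4,4-dimethylnona-2,8-dienoate, via methyl (2E,5S,8Z)-9-(9-borabicyclo[3.3.1]nonan-9-yl)-8-bromo-5-[(tert-butyldimethylsilyl)oxy]-4,4-dimethylnona-2,8-dienoate 16 (not isolated)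
Conditions: B-bromo-9-BBN (1.3 equiv), CH2Cl2, 0 °C; then AcOH, 0 °C → rt; aq NaHCO3 work-up
Reagents that add atoms: B-bromo-9-borabicyclo[3.3.1]nonane, BrB1C2CCCC1CCC2
Why: Haloboration adds B–Br syn across the terminal alkyne with bromine on the internal carbon, and protodeboronation of the alkenylborane by acetic acid gives the 2-bromo-1-alkene, the reagent reacting with terminal alkynes far faster than with alkenes or esters.

Step 11
Reactants: 17 methyl (2E,5S)-8-bromo-5-[(tert-butyldimethylsilyl)oxy]-4,4-dimethylnona-2,8-dienoate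
Product: 18 methyl 2-[(1R,3S)-3-[(tert-butyldimethylsilyl)oxy]-2,2-dimethyl-6-methylidenecyclohexyl]acetate
Conditions: Bu3SnH (1.3 equiv) and AIBN (0.2 equiv) added by syringe pump over 6 h, PhH (0.01 M), 80 °C
Reagents that add atoms: none
Why: The stannyl radical abstracts bromine from 17 to give a σ vinyl radical at C6, which adds to the enoate β-carbon C1, and the ester-stabilised radical so formed takes hydrogen from Bu3SnH and carries the chain. The closest known reaction type is the tin-hydride-mediated cyclisation of vinyl radicals onto α,β-unsaturated esters. The single carbocycle closes in the 6-exo-trig mode by forming C6–C1, and the radical carbon itself becomes the methylene-bearing ring carbon. The new centre C1 (R) is controlled by the C3 stereocentre through a chair-like transition state in which the C3 silyloxy group and the acrylate arm are both equatorial, which should give the cis-1,3 product. The step needs 6-exo over 7-endo closure and cyclisation ahead of direct reduction; these are secured by the polarity match of the nucleophilic vinyl radical with the electron-poor β-carbon, the gem-dimethyl effect, the absence of a 1,5-transferable hydrogen (C2 is quaternary) and slow stannane addition at high dilution.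

Step 12
Reactants: 18 methyl 2-[(1R,3S)-3-[(tert-butyldimethylsilyl)oxy]-2,2-dimethyl-6-methylidenecyclohexyl]acetate
Product: 19 2-[(1R,3S)-3-[(tert-butyldimethylsilyl)oxy]-2,2-dimethyl-6-methylidenecyclohexyl]ethan-1-ol
Conditions: i-Bu2AlH (2.5 equiv), CH2Cl2, −78 → 0 °C; aq potassium sodium tartrate work-up
Reagents that add atoms: none
Why: Hydride reduction of the ester with excess aluminium hydride gives the primary alcohol without touching the silyl ether, the 1,1-disubstituted alkene or either stereocentre.

Step 13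
Reactants: 19 2-[(1R,3S)-3-[(tert-butyldimethylsilyl)oxy]-2,2-dimethyl-6-methylidenecyclohexyl]ethan-1-ol
Product: 20 tert-butyl{[(1S,3R)-3-(2-iodoethyl)-2,2-dimethyl-4-methylidenecyclohexyl]oxy}dimethylsilane
Conditions: PPh3, I2, imidazole, CH2Cl2, 0 °C → rt
Reagents that add atoms: iodine, II
Why: The Appel reaction converts the unhindered primary alcohol to the iodide by SN2 displacement of the alkoxyphosphonium ion, with no stereocentre involved.

Step 14
Reactants: 21 (2E,6E)-farnesol
Product: 22 (2E,6E)-1-bromo-3,7,11-trimethyldodeca-2,6,10-triene (farnesyl bromide)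
Conditions: PBr3, Et2O, −10 → 0 °C; used crude
Reagents that add atoms: phosphorus tribromide, BrP(Br)Br
Why: Bromination of the primary allylic alcohol with PBr3 at low temperature (SN2 at the primary carbon) preserves the (2E,6E) geometry.

Step 15
Reactants: 22 (2E,6E)-1-bromo-3,7,11-trimethyldodeca-2,6,10-triene; 23 propyne
Product: 26 (6E,10E)-7,11,15-trimethylhexadeca-6,10,14-trien-2-yne, via 1,3-dilithiopropyne 24 (not isolated), via [(5E,9E)-6,10,14-trimethylpentadeca-5,9,13-trien-1-yn-1-yl]lithium 25 (not isolated)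
Conditions: 23, n-BuLi (2 equiv), TMEDA, Et2O/hexane, −78 → 0 °C; then 22, −78 °C → rt; then MeI (excess), THF, 0 °C → rt
Reagents that add atoms: iodomethane, CI
Why: Double deprotonation of propyne gives 1,3-dilithiopropyne, whose more basic propargylic carbon displaces the primary allylic bromide (SN2 alkylation of a propargyl dianion equivalent) with the alkene geometry intact, and the lithium acetylide that remains is C-methylated by iodomethane in the same flask to give the 2-alkyne needed for regiocontrolled hydrometalation.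

Step 16
Reactants: 26 (6E,10E)-7,11,15-trimethylhexadeca-6,10,14-trien-2-yne
Product: 28 (2E,6E,10E)-2-iodo-7,11,15-trimethylhexadeca-2,6,10,14-tetraene, via chlorobis(cyclopentadienyl)[(2E,6E,10E)-7,11,15-trimethylhexadeca-2,6,10,14-tetraen-2-yl]zirconium 27 (not isolated)
Conditions: Cp2Zr(H)Cl (2.5 equiv), THF, 50 °C; then I2, THF, 0 °C
Reagents that add atoms: iodine, II
Why: Hydrozirconation with excess Cp2Zr(H)Cl under equilibrating conditions places zirconium by syn addition on the less hindered alkyne carbon next to the methyl group, iodinolysis with retention gives the (E)-2-iodo-2-alkene, and the trisubstituted alkenes are inert to the reagent.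

Step 17
Reactants: 20 tert-butyl{[(1S,3R)-3-(2-iodoethyl)-2,2-dimethyl-4-methylidenecyclohexyl]oxy}dimethylsilane; 28 (2E,6E,10E)-2-iodo-7,11,15-trimethylhexadeca-2,6,10,14-tetraene
Product: 30 tert-butyl{[(1S,3R)-2,2-dimethyl-4-methylidene-3-[(3E,7E,11E)-3,8,12,16-tetramethylheptadeca-3,7,11,15-tetraen-1-yl]cyclohexyl]oxy}dimethylsilane, via {2-[(1R,3S)-3-[(tert-butyldimethylsilyl)oxy]-2,2-dimethyl-6-methylidenecyclohexyl]ethyl}(iodo)zinc 29 (not isolated)
Conditions: 20, Zn dust (activated with BrCH2CH2Br and Me3SiCl), LiCl, THF, 40 °C; then 28, Pd(PPh3)4 (5 mol %), THF, 45 °C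
Reagents that add atoms: none
Why: In this Negishi coupling, zinc inserts into the primary C–I bond, the alkylzinc iodide transmetalates to the alkenylpalladium iodide formed from 28 and zerovalent palladium, and reductive elimination forms C2′–C3′ with retention of the (E) geometry; a pent-4-enyl-type zinc reagent has no favourable cyclisation mode.

Step 18
Reactants: 30 tert-butyl{[(1S,3R)-2,2-dimethyl-4-methylidene-3-[(3E,7E,11E)-3,8,12,16-tetramethylheptadeca-3,7,11,15-tetraen-1-yl]cyclohexyl]oxy}dimethylsilane
Product: 31 achilleol A, (1S,3R)-2,2-dimethyl-4-methylidene-3-[(3E,7E,11E)-3,8,12,16-tetramethylheptadeca-3,7,11,15-tetraen-1-yl]cyclohexan-1-ol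
Conditions: Bu4NF, THF, rt → 50 °C
Reagents that add atoms: none
Why: Fluoride-driven cleavage of the silyl ether (desilylation) frees the C3 alcohol without affecting the polyene or either stereocentre.

Compound list
1 | (R)-pantolactone, (3R)-3-hydroxy-4,4-dimethyloxolan-2-one | CC1(C)COC(=O)[C@@H]1O | starting material
2 | (2R)-3,3-dimethylbutane-1,2,4-triol | OC[C@H](O)C(C)(C)CO | intermediate
3 | [(2R,4R)-2-(4-methoxyphenyl)-5,5-dimethyl-1,3-dioxan-4-yl]methanol | OC[C@@H]1O[C@H](c2ccc(OC)cc2)OCC1(C)C | intermediate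
4 | [(2R,4R)-2-(4-methoxyphenyl)-5,5-dimethyl-1,3-dioxan-4-yl]methyl trifluoromethanesulfonate | FC(F)(F)S(=O)(=O)OC[C@@H]1O[C@H](c2ccc(OC)cc2)OCC1(C)C | intermediate
5 | 1-(trimethylsilyl)propyne | CC#C[Si](C)(C)C | starting material
6 | [3-(trimethylsilyl)prop-2-yn-1-yl]lithium | [Li]CC#C[Si](C)(C)C | intermediate
7 | trimethyl{4-[(2R,4S)-2-(4-methoxyphenyl)-5,5-dimethyl-1,3-dioxan-4-yl]but-1-yn-1-yl}silane | C[Si](C)(C)C#CCC[C@@H]1O[C@H](c2ccc(OC)cc2)OCC1(C)C | intermediate
8 | (2R,4S)-4-(but-3-yn-1-yl)-2-(4-methoxyphenyl)-5,5-dimethyl-1,3-dioxane | C#CCC[C@@H]1O[C@H](c2ccc(OC)cc2)OCC1(C)C | intermediate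
9 | (3S)-3-[(4-methoxybenzyl)oxy]-2,2-dimethylhept-6-yn-1-ol | C#CCC[C@H](OCc1ccc(OC)cc1)C(C)(C)CO | intermediate
10 | (3S)-3-[(4-methoxybenzyl)oxy]-2,2-dimethylhept-6-ynal | C#CCC[C@H](OCc1ccc(OC)cc1)C(C)(C)C=O | intermediate
11 | trimethyl phosphonoacetate | COC(=O)CP(=O)(OC)OC | starting material
12 | sodium (dimethoxyphosphoryl)(methoxycarbonyl)methanide | [Na+].COC(=O)[CH-]P(=O)(OC)OC | intermediate
13 | methyl (2E,5S)-5-[(4-methoxybenzyl)oxy]-4,4-dimethylnon-2-en-8-ynoate | C#CCC[C@H](OCc1ccc(OC)cc1)C(C)(C)/C=C/C(=O)OC | intermediate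
14 | methyl (2E,5S)-5-hydroxy-4,4-dimethylnon-2-en-8-ynoate | C#CCC[C@H](O)C(C)(C)/C=C/C(=O)OC | intermediate
15 | methyl (2E,5S)-5-[(tert-butyldimethylsilyl)oxy]-4,4-dimethylnon-2-en-8-ynoate | C#CCC[C@H](O[Si](C)(C)C(C)(C)C)C(C)(C)/C=C/C(=O)OC | intermediate
16 | methyl (2E,5S,8Z)-9-(9-borabicyclo[3.3.1]nonan-9-yl)-8-bromo-5-[(tert-butyldimethylsilyl)oxy]-4,4-dimethylnona-2,8-dienoate | Br/C(CC[C@H](O[Si](C)(C)C(C)(C)C)C(C)(C)/C=C/C(=O)OC)=C\B1C2CCCC1CCC2 | intermediate
17 | methyl (2E,5S)-8-bromo-5-[(tert-butyldimethylsilyl)oxy]-4,4-dimethylnona-2,8-dienoate | C=C(Br)CC[C@H](O[Si](C)(C)C(C)(C)C)C(C)(C)/C=C/C(=O)OC | intermediate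
18 | methyl 2-[(1R,3S)-3-[(tert-butyldimethylsilyl)oxy]-2,2-dimethyl-6-methylidenecyclohexyl]acetate | C=C1CC[C@H](O[Si](C)(C)C(C)(C)C)C(C)(C)[C@@H]1CC(=O)OC | intermediate
19 | 2-[(1R,3S)-3-[(tert-butyldimethylsilyl)oxy]-2,2-dimethyl-6-methylidenecyclohexyl]ethan-1-ol | C=C1CC[C@H](O[Si](C)(C)C(C)(C)C)C(C)(C)[C@@H]1CCO | intermediate
20 | tert-butyl{[(1S,3R)-3-(2-iodoethyl)-2,2-dimethyl-4-methylidenecyclohexyl]oxy}dimethylsilane | C=C1CC[C@H](O[Si](C)(C)C(C)(C)C)C(C)(C)[C@@H]1CCI | intermediate
21 | (2E,6E)-farnesol | CC(C)=CCC/C(C)=C/CC/C(C)=C/CO | starting material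
22 | (2E,6E)-1-bromo-3,7,11-trimethyldodeca-2,6,10-triene | CC(C)=CCC/C(C)=C/CC/C(C)=C/CBr | intermediate
23 | propyne, prop-1-yne | CC#C | starting material
24 | 1,3-dilithiopropyne, (prop-1-yne-1,3-diyl)dilithium | [Li]CC#C[Li] | intermediate
25 | [(5E,9E)-6,10,14-trimethylpentadeca-5,9,13-trien-1-yn-1-yl]lithium | CC(C)=CCC/C(C)=C/CC/C(C)=C/CCC#C[Li] | intermediate
26 | (6E,10E)-7,11,15-trimethylhexadeca-6,10,14-trien-2-yne | CC(C)=CCC/C(C)=C/CC/C(C)=C/CCC#CC | intermediate
27 | chlorobis(cyclopentadienyl)[(2E,6E,10E)-7,11,15-trimethylhexadeca-2,6,10,14-tetraen-2-yl]zirconium | C/C(=C\CC/C=C(\C)CC/C=C(\C)CCC=C(C)C)[Zr](Cl)(C1C=CC=C1)C1C=CC=C1 | intermediate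
28 | (2E,6E,10E)-2-iodo-7,11,15-trimethylhexadeca-2,6,10,14-tetraene | C/C(I)=C\CC/C=C(\C)CC/C=C(\C)CCC=C(C)C | intermediate
29 | {2-[(1R,3S)-3-[(tert-butyldimethylsilyl)oxy]-2,2-dimethyl-6-methylidenecyclohexyl]ethyl}(iodo)zinc | C=C1CC[C@H](O[Si](C)(C)C(C)(C)C)C(C)(C)[C@@H]1CC[Zn]I | intermediate
30 | tert-butyl{[(1S,3R)-2,2-dimethyl-4-methylidene-3-[(3E,7E,11E)-3,8,12,16-tetramethylheptadeca-3,7,11,15-tetraen-1-yl]cyclohexyl]oxy}dimethylsilane | C=C1CC[C@H](O[Si](C)(C)C(C)(C)C)C(C)(C)[C@@H]1CC/C(C)=C/CC/C=C(\C)CC/C=C(\C)CCC=C(C)C | intermediate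
31 | achilleol A, (1S,3R)-2,2-dimethyl-4-methylidene-3-[(3E,7E,11E)-3,8,12,16-tetramethylheptadeca-3,7,11,15-tetraen-1-yl]cyclohexan-1-ol | C=C1CC[C@H](O)C(C)(C)[C@@H]1CC/C(C)=C/CC/C=C(\C)CC/C=C(\C)CCC=C(C)C | target

Total step count: 18. Longest linear sequence: 15 steps (steps 1–13, 17 and 18, from (R)-pantolactone); the side-chain branch from farnesol is steps 14–16.

Steps most likely to fail

Step 11. The vinyl radical may take hydrogen from the stannane before it cyclises, or abstract a hydrogen from a C2 methyl group by a 1,6-shift. The cis selectivity may also erode if the chair with an axial silyloxy group competes. The fallback replaces the radical chain by a two-electron organometallic closure of the same bond. It sets out from 17: oxidative addition of the C–Br bond to zerovalent nickel (Ni(cod)2, Et3N, MeCN, rt) and intramolecular 6-exo carbometalation of the enoate should give a nickel enolate. Et3SiH intercepts this by hydride transfer to nickel, bromide leaving on silicon, ahead of β-hydride elimination, and C–H reductive elimination should give 18 directly. It rejoins the route at 18 and makes no new compound.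

Step 10. The Lewis-acidic bromoborane may attack the silyl ether or the ester, deliver bromide to the enoate in a conjugate sense, or leave the alkenylborane incompletely protonated. The fallback dispenses with the bromide and generates the same C6 vinyl radical from the alkyne. It sets out from 15: Bu3SnH and AIBN in benzene at 80 °C add a stannyl radical to the terminal alkyne carbon, and 6-exo closure onto the enoate should give the exocyclic vinylstannane methyl 2-[(1S,3S)-3-[(tert-butyldimethylsilyl)oxy]-2,2-dimethyl-6-[(tributylstannyl)methylidene]cyclohexyl]acetate F1. F1 has the same spatial arrangement as 18 (the C1 descriptor changes by priority only) and its alkene geometry is immaterial. Protodestannylation with TsOH·H2O in CH2Cl2 at 0 °C should then give 18, where the route is rejoined.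

Step 17. Zinc insertion may be slow or incomplete, the alkylzinc may be protonated, and the alkylpalladium intermediate may undergo β-hydride elimination or homocoupling instead of productive reductive elimination. The fallback is a B-alkyl Suzuki–Miyaura coupling. It sets out from 20: iodine–lithium exchange (t-BuLi, 2 equiv, Et2O, −78 °C) and capture with 9-methoxy-9-BBN should give lithium {2-[(1R,3S)-3-[(tert-butyldimethylsilyl)oxy]-2,2-dimethyl-6-methylidenecyclohexyl]ethyl}(methoxy)-9-borabicyclo[3.3.1]nonan-9-uide F2. F2 is coupled with 28 (Pd(dppf)Cl2, aq K3PO4, DMF/THF, rt) and the route is rejoined at 30.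

Further compounds
F0 | step 11 | none | none
F1 | step 10 | methyl 2-[(1S,3S)-3-[(tert-butyldimethylsilyl)oxy]-2,2-dimethyl-6-[(tributylstannyl)methylidene]cyclohexyl]acetate | CCCC[Sn](CCCC)(CCCC)C=C1CC[C@H](O[Si](C)(C)C(C)(C)C)C(C)(C)[C@@H]1CC(=O)OC
F2 | step 17 | lithium {2-[(1R,3S)-3-[(tert-butyldimethylsilyl)oxy]-2,2-dimethyl-6-methylidenecyclohexyl]ethyl}(methoxy)-9-borabicyclo[3.3.1]nonan-9-uide | [Li+].C=C1CC[C@H](O[Si](C)(C)C(C)(C)C)C(C)(C)[C@@H]1CC[B-]2(OC)C3CCCC2CCC3
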